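**Strategy.** The pentasubstituted resorcinol ring (chromene atoms C4a, C5, C6, C7, C8, C8a) is built, not decorated. A Diels–Alder/aromatisation joins a prenylated, acetoacetate-derived 1,3-dioxygenated diene (bringing C6 with its prenyl group, C7–O, C8–H and C8a–O) to a (benzofuran-2-yl)ethynyl 2-methylpropenyl ketone (bringing C5 with the benzofuran and C4a with the acyl group), and oxa-Michael closure of the pyranone follows in the same flask. One operation closes two rings and fixes all five substituents regiospecifically; the doubly ortho-flanked aryl–benzofuranyl bond is never made by coupling at a hindered arene. The precursors are an open-chain silyl ketene acetal and an alkynyl ketone.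

Key step: step 9

Remark on the chemistry: the target SMILES contains no stereocentre and no stereogenic double bond, so the compound is achiral and no asymmetric step is needed. Intermediates 14, 15, 17 and 21 carry stereocentres that are racemic or mixed and are removed later.

**Step 1**
Reactants: 1 methyl acetoacetate; 2 prenyl bromide (1-bromo-3-methylbut-2-ene)
Product: 4 methyl 7-methyl-3-oxooct-6-enoate, via sodium lithium dianion of methyl acetoacetate 3 (not isolated)
Conditions: NaH, THF, 0 °C; n-BuLi, 0 °C; then 2, 0 °C → rt; 1 M HCl quench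
Reagents that add atoms: none
Why: Acetoacetate dianion γ-alkylation: the terminal carbanion is the more nucleophilic site and should displace the primary allylic bromide by SN2.

**Step 2**
Reactants: 4 methyl 7-methyl-3-oxooct-6-enoate
Product: 5 methyl 7-methyl-3-(triisopropylsilyloxy)octa-2,6-dienoate (C2=C3 geometry of no consequence, it becomes a single bond in step 3)
Conditions: TIPSOTf, Et3N, CH2Cl2, 0 °C
Reagents that add atoms: triisopropylsilyl trifluoromethanesulfonate, CC(C)[Si](OS(=O)(=O)C(F)(F)F)(C(C)C)C(C)C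
Why: Soft enolisation and O-silylation of a β-keto ester with a silyl triflate and an amine base; this places the robust silyl group on the oxygen that becomes C7–O.

**Step 3**
Reactants: 5 methyl 7-methyl-3-(triisopropylsilyloxy)octa-2,6-dienoate
Product: 7 (3Z)-1-methoxy-7-methyl-3-(triisopropylsilyloxy)-1-(trimethylsilyloxy)octa-1,3,6-triene, via lithium dienolate of 5 6 (not isolated)
Conditions: LDA, THF, −78 °C; TMSCl, −78 → 0 °C; non-aqueous work-up, used crude
Reagents that add atoms: chlorotrimethylsilane, C[Si](C)(C)Cl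
Why: Kinetic γ-deprotonation of the vinylogous ester and O-silylation give the 1-alkoxy-1,3-bis(silyloxy)diene; the 3Z geometry (side chain trans to C2) is expected because the alternative suffers A(1,3) strain.

**Step 4**
Reactants: 8 benzofuran-6-ol
Product: 9 6-(triisopropylsilyloxy)benzofuran
Conditions: TIPSCl, imidazole, DMF, rt
Reagents that add atoms: chlorotriisopropylsilane, CC(C)[Si](Cl)(C(C)C)C(C)C
Why: Standard phenol silylation; the aryl TIPS ether tolerates organolithium, Pd/Cu, heat, dilute acid and borohydride and is removed by fluoride.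

**Step 5**
Reactants: 9 6-(triisopropylsilyloxy)benzofuran
Product: 11 2-iodo-6-(triisopropylsilyloxy)benzofuran, via 2-lithio-6-(triisopropylsilyloxy)benzofuran 10 (not isolated)
Conditions: n-BuLi, THF, −78 °C; I2, −78 °C → rt
Reagents that add atoms: iodine, II
Why: Directed deprotonation at C2, the most acidic C–H of a benzofuran (α to the ring oxygen), followed by iodinolysis of the aryllithium.

**Step 6**
Reactants: 12 3-methylbut-2-enal; 13 ethynylmagnesium bromide
Product: 14 rac-5-methylhex-4-en-1-yn-3-ol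
Conditions: THF, 0 °C; sat. aq. NH4Cl
Reagents that add atoms: none
Why: 1,2-Addition of an alkynyl Grignard reagent to an enal; the new carbinol centre is racemic and is oxidised away in step 8.

**Step 7**
Reactants: 11 2-iodo-6-(triisopropylsilyloxy)benzofuran; 14 rac-5-methylhex-4-en-1-yn-3-ol
Product: 15 rac-5-methyl-1-[6-(triisopropylsilyloxy)benzofuran-2-yl]hex-4-en-1-yn-3-ol
Conditions: PdCl2(PPh3)2 (cat.), CuI (cat.), Et3N, THF, rt
Reagents that add atoms: none
Why: Sonogashira coupling of a reactive 2-iodoheteroarene with a terminal alkyne at an unhindered position.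

**Step 8**
Reactants: 15 rac-5-methyl-1-[6-(triisopropylsilyloxy)benzofuran-2-yl]hex-4-en-1-yn-3-ol
Product: 16 5-methyl-1-[6-(triisopropylsilyloxy)benzofuran-2-yl]hex-4-en-1-yn-3-one
Conditions: activated MnO2, CH2Cl2, rt
Reagents that add atoms: none
Why: MnO2 oxidation of an alcohol that is both allylic and propargylic should be fast and leaves the benzofuran and silyl ether untouched.

**Step 9**
Reactants: 7 (3Z)-1-methoxy-7-methyl-3-(triisopropylsilyloxy)-1-(trimethylsilyloxy)octa-1,3,6-triene; 16 5-methyl-1-[6-(triisopropylsilyloxy)benzofuran-2-yl]hex-4-en-1-yn-3-one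
Product: 20 2,2-dimethyl-6-(3-methylbut-2-enyl)-7-(triisopropylsilyloxy)-5-[6-(triisopropylsilyloxy)benzofuran-2-yl]chroman-4-one, via cyclohexa-1,4-diene cycloadduct 17 (not isolated), via aryl trimethylsilyl ether 18 (not isolated), via 2-hydroxyaryl enone 19 (not isolated)
Conditions: 7 (excess), PhMe, 110 °C, sealed tube; then 1 M aq. HCl, THF, rt → 40 °C
Reagents that add atoms: none
Why: This is a polarised normal-demand [4+2] cycloaddition of a 1-alkoxy-1,3-bis(silyloxy)diene with an acetylenic ketone, the known resorcinol benzannulation: the nucleophilic γ-carbon C4 of 7 bonds to the β-carbon of ynone 16 and the ketene-acetal carbon C1 to the α-carbon, so the acyl group lands next to the former ester carbon and the benzofuran next to the prenyl-bearing carbon. Cycloadduct 17 (two stereocentres, both erased) should aromatise in the hot, water-free mixture by 1,4-elimination of methanol to aryl TMS ether 18, which closes ring A by cycloaddition/aromatisation and locks the C7 oxygen as the aryl TIPS ether. Aqueous acid then cleaves only the TMS ether to phenol 19, whose hydroxyl, the only one ortho to the acyl group, adds 6-endo-trig (oxa-Michael, as in 2'-hydroxyaryl enone to chromanone closures) to the β,β-dimethyl enone to close the pyranone of 20; no stereocentre is formed. The step needs regioselectivity (secured by the 1,1,3-trioxygenation of the diene and the ynone carbonyl, which polarise both partners in the same sense), chemoselectivity for the alkyne over the trisubstituted enone (steric and electronic), and a 3Z diene able to reach the s-cis conformation.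

**Step 10**
Reactants: 20 2,2-dimethyl-6-(3-methylbut-2-enyl)-7-(triisopropylsilyloxy)-5-[6-(triisopropylsilyloxy)benzofuran-2-yl]chroman-4-one
Product: 22 bis(triisopropylsilyl) ether of cathafuran C, via rac-chroman-4-ol 21 (not isolated)
Conditions: NaBH4, THF/MeOH, 0 °C → rt; then p-TsOH·H2O (cat.), PhMe, 40 °C
Reagents that add atoms: none
Why: Borohydride reduction gives the benzylic alcohol (racemic centre, destroyed at once), and acid-catalysed E1 dehydration through the ortho,para-oxygen-stabilised benzylic cation should give the conjugated 2H-chromene; both phenols are silylated, so the prenyl group cannot cyclise to a chroman.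

**Step 11**
Reactants: 22 bis(triisopropylsilyl) ether of cathafuran C
Product: 23 cathafuran C
Conditions: TBAF, AcOH, THF, 0 °C → rt
Reagents that add atoms: none
Why: Fluoride cleavage of both aryl Si–O bonds; acetic acid buffering protects the electron-rich phenol and chromene from base-mediated oxidation.

**Compound list**

1 | methyl acetoacetate | COC(=O)CC(C)=O | starting material
2 | prenyl bromide (1-bromo-3-methylbut-2-ene) | CC(C)=CCBr | starting material
3 | sodium lithium dianion of methyl acetoacetate | [Na+].[Li+].C=C([O-])C=C([O-])OC | intermediate (not isolated)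
4 | methyl 7-methyl-3-oxooct-6-enoate | COC(=O)CC(=O)CCC=C(C)C | intermediate
5 | methyl 7-methyl-3-(triisopropylsilyloxy)octa-2,6-dienoate (C2=C3 geometry not assigned) | COC(=O)C=C(CCC=C(C)C)O[Si](C(C)C)(C(C)C)C(C)C | intermediate
6 | lithium dienolate of 5 | [Li+].COC([O-])=CC(O[Si](C(C)C)(C(C)C)C(C)C)=CCC=C(C)C | intermediate (not isolated)
7 | (3Z)-1-methoxy-7-methyl-3-(triisopropylsilyloxy)-1-(trimethylsilyloxy)octa-1,3,6-triene (C1=C2 geometry not assigned) | COC(O[Si](C)(C)C)=C/C(O[Si](C(C)C)(C(C)C)C(C)C)=C/CC=C(C)C | intermediate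
8 | benzofuran-6-ol | Oc1ccc2ccoc2c1 | starting material
9 | 6-(triisopropylsilyloxy)benzofuran | CC(C)[Si](Oc1ccc2ccoc2c1)(C(C)C)C(C)C | intermediate
10 | 2-lithio-6-(triisopropylsilyloxy)benzofuran | [Li]c1cc2ccc(O[Si](C(C)C)(C(C)C)C(C)C)cc2o1 | intermediate (not isolated)
11 | 2-iodo-6-(triisopropylsilyloxy)benzofuran | Ic1cc2ccc(O[Si](C(C)C)(C(C)C)C(C)C)cc2o1 | intermediate
12 | 3-methylbut-2-enal | CC(C)=CC=O | starting material
13 | ethynylmagnesium bromide | C#C[Mg]Br | starting material
14 | rac-5-methylhex-4-en-1-yn-3-ol | CC(C)=CC(O)C#C | intermediate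
15 | rac-5-methyl-1-[6-(triisopropylsilyloxy)benzofuran-2-yl]hex-4-en-1-yn-3-ol | CC(C)=CC(O)C#Cc1cc2ccc(O[Si](C(C)C)(C(C)C)C(C)C)cc2o1 | intermediate
16 | 5-methyl-1-[6-(triisopropylsilyloxy)benzofuran-2-yl]hex-4-en-1-yn-3-one | CC(C)=CC(=O)C#Cc1cc2ccc(O[Si](C(C)C)(C(C)C)C(C)C)cc2o1 | intermediate
17 | 1-{6-methoxy-3-(3-methylbut-2-enyl)-4-(triisopropylsilyloxy)-2-[6-(triisopropylsilyloxy)benzofuran-2-yl]-6-(trimethylsilyloxy)cyclohexa-1,4-dien-1-yl}-3-methylbut-2-en-1-one (diastereomer mixture, racemic) | COC1(O[Si](C)(C)C)C=C(O[Si](C(C)C)(C(C)C)C(C)C)C(CC=C(C)C)C(c2cc3ccc(O[Si](C(C)C)(C(C)C)C(C)C)cc3o2)=C1C(=O)C=C(C)C | intermediate (not isolated)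
18 | 3-methyl-1-{3-(3-methylbut-2-enyl)-4-(triisopropylsilyloxy)-2-[6-(triisopropylsilyloxy)benzofuran-2-yl]-6-(trimethylsilyloxy)phenyl}but-2-en-1-one | CC(C)=CCc1c(O[Si](C(C)C)(C(C)C)C(C)C)cc(O[Si](C)(C)C)c(C(=O)C=C(C)C)c1-c1cc2ccc(O[Si](C(C)C)(C(C)C)C(C)C)cc2o1 | intermediate (not isolated)
19 | 1-{6-hydroxy-3-(3-methylbut-2-enyl)-4-(triisopropylsilyloxy)-2-[6-(triisopropylsilyloxy)benzofuran-2-yl]phenyl}-3-methylbut-2-en-1-one | CC(C)=CCc1c(O[Si](C(C)C)(C(C)C)C(C)C)cc(O)c(C(=O)C=C(C)C)c1-c1cc2ccc(O[Si](C(C)C)(C(C)C)C(C)C)cc2o1 | intermediate (not isolated)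
20 | 2,2-dimethyl-6-(3-methylbut-2-enyl)-7-(triisopropylsilyloxy)-5-[6-(triisopropylsilyloxy)benzofuran-2-yl]chroman-4-one | CC(C)=CCc1c(O[Si](C(C)C)(C(C)C)C(C)C)cc2OC(C)(C)CC(=O)c2c1-c1cc3ccc(O[Si](C(C)C)(C(C)C)C(C)C)cc3o1 | intermediate
21 | rac-2,2-dimethyl-6-(3-methylbut-2-enyl)-7-(triisopropylsilyloxy)-5-[6-(triisopropylsilyloxy)benzofuran-2-yl]chroman-4-ol | CC(C)=CCc1c(O[Si](C(C)C)(C(C)C)C(C)C)cc2OC(C)(C)CC(O)c2c1-c1cc3ccc(O[Si](C(C)C)(C(C)C)C(C)C)cc3o1 | intermediate (not isolated)
22 | bis(triisopropylsilyl) ether of cathafuran C: 2,2-dimethyl-6-(3-methylbut-2-enyl)-7-(triisopropylsilyloxy)-5-[6-(triisopropylsilyloxy)benzofuran-2-yl]-2H-chromene | CC(C)=CCc1c(O[Si](C(C)C)(C(C)C)C(C)C)cc2OC(C)(C)C=Cc2c1-c1cc3ccc(O[Si](C(C)C)(C(C)C)C(C)C)cc3o1 | intermediate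
23 | cathafuran C: 2-[7-hydroxy-2,2-dimethyl-6-(3-methylbut-2-enyl)-2H-chromen-5-yl]benzofuran-6-ol | CC(C)=CCc1c(O)cc2c(c1-c1cc3ccc(O)cc3o1)C=CC(C)(C)O2 | target

**Step count.** Total: 11 steps. Longest linear sequence: 7 steps (steps 4, 5, 7, 8, 9, 10, 11 from benzofuran-6-ol).

**Steps most likely to fail**

Step 9. The cycloaddition may be too slow: the ynone carries an electron-rich heteroaryl group at its β-carbon and both new bonds form at congested centres, so thermal decomposition or protodesilylation of the ketene acetal could outrun ring formation. The fallback sets out from 11 and 7 and comes back at 22. Sonogashira coupling of 11 with propargyl alcohol would give 3-[6-(triisopropylsilyloxy)benzofuran-2-yl]prop-2-yn-1-ol F1, and MnO2 oxidation the ynal F2, a smaller and more electron-poor dienophile. Its cycloaddition with 7 (PhMe, 80 °C) should give cycloadduct F3, which loses methanol to the aryl trimethylsilyl ether F4; mild aqueous acid then frees the salicylaldehyde F5. Addition of 2-methylprop-1-enylmagnesium bromide (2.2 equiv, THF, 0 °C) would give the ortho-hydroxybenzylic allylic alcohol F6. Dehydration (PPTS cat., PhMe, 60 °C) to the ortho-quinone methide F7 and oxa-6π electrocyclisation would deliver 22 directly. The pyran ring is then closed by electrocyclisation instead of conjugate addition, and steps 9 and 10 are replaced.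

Step 10. Hydride delivery to the peri-shielded, electron-rich ketone may be sluggish, and in the acid step the benzylic cation could be captured by C3 of the neighbouring benzofuran (peri Friedel–Crafts closure) or the prenyl alkene could be protonated. The fallback sets out from 20 and comes back at 22 without any carbocation. Enolisation and O-triflation (KHMDS, PhNTf2, THF, −78 °C) would give the enol triflate F8. Palladium-catalysed formate reduction (Pd(OAc)2, PPh3, HCO2H, Et3N, DMF, 60 °C) would replace the triflate by hydrogen and give 22.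

Step 3. Kinetic γ-deprotonation of the hindered TIPS enol ether may be incomplete or unselective, C-silylation may compete, and the ketene acetal may hydrolyse on handling. The fallback sets out from 4 and comes back at 20. It abandons the strong-base step and moves the C7–O protection to after the benzannulation. Double soft enolisation of 4 (TMSOTf 2.2 equiv, Et3N, Et2O, 0 °C) would give the bis(trimethylsilyloxy)diene F9 in one operation. Under the conditions of step 9 with 16 this should pass through cycloadduct F10 and the bis(trimethylsilyl) aryl ether F11. Acid work-up would give the dihydroxyaryl enone F12, which closes to the 7-hydroxychromanone F13. Silylation of its single free phenol (TIPSCl, imidazole, DMF) rejoins the route at 20.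

**Further compounds**

F1 | step 9 | 3-[6-(triisopropylsilyloxy)benzofuran-2-yl]prop-2-yn-1-ol | OCC#Cc1cc2ccc(O[Si](C(C)C)(C(C)C)C(C)C)cc2o1
F2 | step 9 | 3-[6-(triisopropylsilyloxy)benzofuran-2-yl]prop-2-ynal | O=CC#Cc1cc2ccc(O[Si](C(C)C)(C(C)C)C(C)C)cc2o1
F3 | step 9 | 6-methoxy-3-(3-methylbut-2-enyl)-4-(triisopropylsilyloxy)-2-[6-(triisopropylsilyloxy)benzofuran-2-yl]-6-(trimethylsilyloxy)cyclohexa-1,4-diene-1-carbaldehyde (not isolated) | COC1(O[Si](C)(C)C)C=C(O[Si](C(C)C)(C(C)C)C(C)C)C(CC=C(C)C)C(c2cc3ccc(O[Si](C(C)C)(C(C)C)C(C)C)cc3o2)=C1C=O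
F4 | step 9 | 3-(3-methylbut-2-enyl)-4-(triisopropylsilyloxy)-2-[6-(triisopropylsilyloxy)benzofuran-2-yl]-6-(trimethylsilyloxy)benzaldehyde (not isolated) | CC(C)=CCc1c(O[Si](C(C)C)(C(C)C)C(C)C)cc(O[Si](C)(C)C)c(C=O)c1-c1cc2ccc(O[Si](C(C)C)(C(C)C)C(C)C)cc2o1
F5 | step 9 | 6-hydroxy-3-(3-methylbut-2-enyl)-4-(triisopropylsilyloxy)-2-[6-(triisopropylsilyloxy)benzofuran-2-yl]benzaldehyde | CC(C)=CCc1c(O[Si](C(C)C)(C(C)C)C(C)C)cc(O)c(C=O)c1-c1cc2ccc(O[Si](C(C)C)(C(C)C)C(C)C)cc2o1
F6 | step 9 | rac-2-(1-hydroxy-3-methylbut-2-enyl)-4-(3-methylbut-2-enyl)-5-(triisopropylsilyloxy)-3-[6-(triisopropylsilyloxy)benzofuran-2-yl]phenol | CC(C)=CCc1c(O[Si](C(C)C)(C(C)C)C(C)C)cc(O)c(C(O)C=C(C)C)c1-c1cc2ccc(O[Si](C(C)C)(C(C)C)C(C)C)cc2o1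
F7 | step 9 | ortho-quinone methide from F6: 6-(3-methylbut-2-enylidene)-4-(3-methylbut-2-enyl)-3-(triisopropylsilyloxy)-5-[6-(triisopropylsilyloxy)benzofuran-2-yl]cyclohexa-2,4-dien-1-one (not isolated) | O=C1C=C(O[Si](C(C)C)(C(C)C)C(C)C)C(CC=C(C)C)=C(c2cc3ccc(O[Si](C(C)C)(C(C)C)C(C)C)cc3o2)C1=CC=C(C)C
F8 | step 10 | 2,2-dimethyl-6-(3-methylbut-2-enyl)-7-(triisopropylsilyloxy)-5-[6-(triisopropylsilyloxy)benzofuran-2-yl]-2H-chromen-4-yl trifluoromethanesulfonate | CC(C)=CCc1c(O[Si](C(C)C)(C(C)C)C(C)C)cc2OC(C)(C)C=C(OS(=O)(=O)C(F)(F)F)c2c1-c1cc3ccc(O[Si](C(C)C)(C(C)C)C(C)C)cc3o1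
F9 | step 3 | 1-methoxy-7-methyl-1,3-bis(trimethylsilyloxy)octa-1,3,6-triene | COC(O[Si](C)(C)C)=CC(O[Si](C)(C)C)=CCC=C(C)C
F10 | step 3 | 1-{6-methoxy-3-(3-methylbut-2-enyl)-2-[6-(triisopropylsilyloxy)benzofuran-2-yl]-4,6-bis(trimethylsilyloxy)cyclohexa-1,4-dien-1-yl}-3-methylbut-2-en-1-one (not isolated) | COC1(O[Si](C)(C)C)C=C(O[Si](C)(C)C)C(CC=C(C)C)C(c2cc3ccc(O[Si](C(C)C)(C(C)C)C(C)C)cc3o2)=C1C(=O)C=C(C)C
F11 | step 3 | 3-methyl-1-{3-(3-methylbut-2-enyl)-2-[6-(triisopropylsilyloxy)benzofuran-2-yl]-4,6-bis(trimethylsilyloxy)phenyl}but-2-en-1-one (not isolated) | CC(C)=CCc1c(O[Si](C)(C)C)cc(O[Si](C)(C)C)c(C(=O)C=C(C)C)c1-c1cc2ccc(O[Si](C(C)C)(C(C)C)C(C)C)cc2o1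
F12 | step 3 | 1-{4,6-dihydroxy-3-(3-methylbut-2-enyl)-2-[6-(triisopropylsilyloxy)benzofuran-2-yl]phenyl}-3-methylbut-2-en-1-one (not isolated) | CC(C)=CCc1c(O)cc(O)c(C(=O)C=C(C)C)c1-c1cc2ccc(O[Si](C(C)C)(C(C)C)C(C)C)cc2o1
F13 | step 3 | 7-hydroxy-2,2-dimethyl-6-(3-methylbut-2-enyl)-5-[6-(triisopropylsilyloxy)benzofuran-2-yl]chroman-4-one | CC(C)=CCc1c(O)cc2OC(C)(C)CC(=O)c2c1-c1cc3ccc(O[Si](C(C)C)(C(C)C)C(C)C)cc3o1
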